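Each step thought possible turns one J into one X, so J and X together stay at 100% of the charge, and the ratio X/J tells the state of a flask.

| flask | J | remark | time |
|---|---|---|---|
| Monday's | 1.4 M | run made earlier |  |
| Tuesday's | 2.2 M | run made earlier |  |
| flask | 1.0 M |  | 5.0 min |

| run | time / min | X / % | J / % |
|---|---|---|---|
| Monday's | 0.833 | 2 | 99 |
| Monday's | 1.50 | 11 | 89 |
| Monday's | 2.50 | 60 | 38 |
| Monday's | 3.00 | 87 | 18 |
| Monday's | 4.00 | 97 | 0 |
| Monday's | 5.00 | 100 | 0 |
| Tuesday's | 0.333 | 0 | 99 |
| Tuesday's | 1.00 | 10 | 89 |
| Tuesday's | 2.00 | 81 | 18 |
| Tuesday's | 2.50 | 100 | 0 |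
| Tuesday's | 4.00 | 96 | 0 |
| Tuesday's | 5.00 | 101 | 3 |

(scatter of a reading: 2 percentage points)
- what was read earlier has a scatter of 2 percentage points, one standard deviation
- steps thought possible: J + X -> 2 X; J -> X
- amount of X in the flask at 5.0 min, in percent of the J charged
- amount of J in the flask at 5.0 min, in percent of the J charged

After its induction period, ln(X/J) climbs almost straight: 2.44 min⁻¹ in Monday's run, 3.69 min⁻¹ in Tuesday's. Scaled in proportion to the charge, down to the flask's 1.0 M, these read 1.75 min⁻¹ and 1.68 min⁻¹, close together, as autocatalysis suggests. From Monday's run we read 3.30 min for the crossing time T, the time at which X equals J, stretched in proportion from the run's charge to the flask's; Tuesday's run reads 3.50 min.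

Then ln(X/J) in the flask is about the scaled slope times the time less T, and the flask's time is 5.0 min. The balance caps X at 100%. T read higher from the higher charge, so for our lower charge we take Monday's T with the smaller slope as our low estimate: 94.6% X. Lowering Monday's T by that whole rise, with the larger slope, gives our high estimate of 96.5%.

The forecast, reading “a lag and then a fast rise”, gives 97% X and 3% J, just above our high estimate. The flask gives 96.9% X and 3.11% J, also above it.

    J + X → 2 X (k = 0.0304 L mol⁻¹ s⁻¹)
    J → X (k = 1.01 × 10⁻⁴ s⁻¹)

In the flask at 5.00 min the half-life of J is 0.39 min by the path through X, far shorter than its 110 min by J → X. The path through X then uses J 290 times as fast. In the flask at 2.50 min, earlier than Monday's T of 3.30 min, J at 75.9% still exceeds X at 24.1%. For the neighbour with 0.25 M of J, Monday's T stretches to 13.2 min, longer than its 5.0 min, and that flask ends with 89.4% J and 10.6% X.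

(The readings are simulated with constants of no real substance; scatter was added.)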